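The target's two upper units come from (–)-epicatechin; the terminal catechin unit is built de novo. Its ring C (O1–C2–C3–C4–C4a–C8a) is disconnected at C3–C4: because C4 is an unsubstituted methylene and the C3 hydroxyl is trans to the C2 aryl group, this bond is a masked C3=C4 alkene. Ring-closing metathesis of an enantioenriched 1-arylallyl 2-vinylaryl ether closes ring C in one operation, and hydroboration anti to the aryl group then sets C3. Orthogonal C4 leaving groups and bromine caps control the two interflavan couplings.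

Key step: step 7

Assumption: the (Sa,S,S) enantiomer of the phosphoramidite ligand in step 6 is taken to deliver the (S)-ether 9; should the sense of induction be the opposite, the (Ra,R,R) enantiomer is used and nothing else changes.

Conventions: flavan numbering (O1, C2, C3, C4, C4a, C5–C8, C8a; ring A = benzo ring, ring C = pyran ring). "4β" means the C4 substituent lies on the face opposite to the C2 aryl group and the C3 oxygen of an epicatechin unit. TBG = 3,4,5-tris(benzyloxy)benzoyl.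

**Terminal catechin unit**

Step 1
Reactants: 1 2,4,6-trihydroxybenzaldehyde
Product: 2 4,6-bis(benzyloxy)-2-hydroxybenzaldehyde
Conditions: BnBr (2.05 equiv), K2CO3 (2.2 equiv), DMF, 0 °C to rt
Reagents that add atoms: benzyl bromide, BrCc1ccccc1
Why: Williamson benzylation of the para hydroxyl and one ortho hydroxyl; the remaining ortho hydroxyl is held back by its hydrogen bond to the formyl group, so two equivalents of benzyl bromide should stop at 2.

Step 2
Reactants: 2 4,6-bis(benzyloxy)-2-hydroxybenzaldehyde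
Product: 3 3,5-bis(benzyloxy)-2-vinylphenol
Conditions: Ph3PCH3Br (2.5 equiv), KOtBu (2.5 equiv), THF, 0 °C to rt
Reagents that add atoms: methyltriphenylphosphonium bromide, C[P+](c1ccccc1)(c1ccccc1)c1ccccc1.[Br-]
Why: Wittig methylenation with excess ylide (one equivalent is consumed by the phenol) should turn the formyl group into the vinyl group whose carbon becomes C4.

Step 3
Reactants: 4 3,4-bis(benzyloxy)benzaldehyde
Product: 5 ethyl (E)-3-[3,4-bis(benzyloxy)phenyl]prop-2-enoate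
Conditions: (EtO)2P(O)CH2CO2Et (1.2 equiv), NaH (1.2 equiv), THF, 0 °C to rt
Reagents that add atoms: triethyl phosphonoacetate, CCOC(=O)CP(=O)(OCC)OCC
Why: Horner–Wadsworth–Emmons olefination with a stabilised phosphonate should give the (E)-cinnamate.

Step 4
Reactants: 5 ethyl (E)-3-[3,4-bis(benzyloxy)phenyl]prop-2-enoate
Product: 6 (E)-3-[3,4-bis(benzyloxy)phenyl]prop-2-en-1-ol
Conditions: i-Bu2AlH (2.5 equiv), CH2Cl2, –78 °C to 0 °C; Rochelle salt work-up
Reagents that add atoms: none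
Why: 1,2-reduction of the conjugated ester by i-Bu2AlH should give the allylic alcohol and leave the alkene and the benzyl ethers untouched.

Step 5
Reactants: 6 (E)-3-[3,4-bis(benzyloxy)phenyl]prop-2-en-1-ol
Product: 7 (E)-3-[3,4-bis(benzyloxy)phenyl]allyl methyl carbonate
Conditions: ClCO2Me (1.5 equiv), pyridine (2 equiv), CH2Cl2, 0 °C
Reagents that add atoms: methyl chloroformate, COC(=O)Cl
Why: acylation of the primary alcohol gives the linear allylic carbonate that serves as electrophile in step 6.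

Step 6
Reactants: 3 3,5-bis(benzyloxy)-2-vinylphenol; 7 (E)-3-[3,4-bis(benzyloxy)phenyl]allyl methyl carbonate
Product: 9 (S)-1-[3,4-bis(benzyloxy)phenyl]allyl 3,5-bis(benzyloxy)-2-vinylphenyl ether, via lithium aryloxide 8 (not isolated)
Conditions: 3 (1.5 equiv), LiN(SiMe3)2 (1.5 equiv), THF, 0 °C; then 7, [Ir(cod)Cl]2 (2 mol %), (Sa,S,S)-O,O'-(1,1'-binaphthyl-2,2'-diyl)-N,N-bis(1-phenylethyl)phosphoramidite (4 mol %), THF, 50 °C
Reagents that add atoms: lithium bis(trimethylsilyl)amide, [Li+].C[Si](C)(C)[N-][Si](C)(C)C (supplies only the lithium of 8)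
Why: iridium-catalysed asymmetric allylic etherification of a linear cinnamyl carbonate with an aryloxide; attack at the aryl-substituted terminus of the allyl iridium complex should give the branched ether, and the chiral phosphoramidite selects the face, setting the future C2 centre as (S).

Step 7
Reactants: 9 (S)-1-[3,4-bis(benzyloxy)phenyl]allyl 3,5-bis(benzyloxy)-2-vinylphenyl ether
Product: 10 (S)-5,7-bis(benzyloxy)-2-[3,4-bis(benzyloxy)phenyl]-2H-chromene
Conditions: second-generation Grubbs catalyst RuCl2(=CHPh)(PCy3)(H2IMes) (5 mol %), 1,4-benzoquinone (10 mol %), CH2Cl2 (0.01 M), 40 °C, dark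
Reagents that add atoms: none
Why: olefin metathesis by the Chauvin mechanism: the ruthenium benzylidene first engages the monosubstituted allylic alkene of 9, the new alkylidene adds across the ortho vinyl group to a ruthenacyclobutane, and cycloreversion releases ethylene and the C3=C4 double bond. The closest known reaction type is ring-closing metathesis of allyl 2-vinylphenyl ethers to 2H-chromenes. Ring C is closed as a six-membered ring by metathesis of two terminal alkenes with the new alkene endocyclic; this is not a polar Baldwin-type closure, and loss of ethylene drives it. No stereocentre is created: C2 is untouched because neither its C–O nor its C–H bond takes part, and the C3 carbinol centre is set in step 8 under control of C2. The step needs cyclisation over oligomerisation and no migration of the allylic double bond; the ortho relationship of the two alkenes on ring A, high dilution and 1,4-benzoquinone as hydride scavenger should secure both.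

Step 8
Reactants: 10 (S)-5,7-bis(benzyloxy)-2-[3,4-bis(benzyloxy)phenyl]-2H-chromene
Product: 12 5,7,3',4'-tetra-O-benzyl-(+)-catechin [(2R,3S)-5,7-bis(benzyloxy)-2-[3,4-bis(benzyloxy)phenyl]chroman-3-ol], via C3-alkylborane 11 (not isolated)
Conditions: BH3·THF (2 equiv), THF, 0 °C to rt; then 3 M NaOH, 30% H2O2, 0 °C to rt
Reagents that add atoms: borane (as BH3·THF), B (supplies the boron of 11 and the new C4 hydrogen); hydrogen peroxide, OO (supplies the C3 oxygen)
Why: hydroboration–oxidation of a flav-3-ene; boron should add to C3 (away from the aryl-bearing C4) on the face anti to the C2 aryl group, and oxidation with retention then gives the 2,3-trans alcohol, i.e. (3S).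

**Upper units from (–)-epicatechin**

Step 9
Reactants: 13 (–)-epicatechin [(2R,3R)]
Product: 14 5,7,3',4'-tetra-O-benzyl-(–)-epicatechin
Conditions: BnBr (4.4 equiv), K2CO3 (5 equiv), DMF, 0 °C to rt
Reagents that add atoms: benzyl bromide, BrCc1ccccc1
Why: Williamson benzylation with a weak base alkylates the four phenols, which are far more acidic than the secondary alcohol, so the C3 hydroxyl should stay free.

Step 10
Reactants: 14 5,7,3',4'-tetra-O-benzyl-(–)-epicatechin
Product: 15 8-bromo-5,7,3',4'-tetra-O-benzylepicatechin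
Conditions: NBS (1.0 equiv), CH2Cl2, –78 °C to rt
Reagents that add atoms: N-bromosuccinimide, O=C1CCC(=O)N1Br
Why: electrophilic aromatic bromination of the phloroglucinol-type ring A, which for 5,7-di-O-benzyl flavans takes place first at C8, installs the cap that later forces coupling to C6.

Step 11
Reactants: 15 8-bromo-5,7,3',4'-tetra-O-benzylepicatechin
Product: 16 8-bromo-4β-(2-ethoxyethoxy)-5,7,3',4'-tetra-O-benzylepicatechin
Conditions: DDQ (2 equiv), 2-ethoxyethanol (5 equiv), CH2Cl2, rt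
Reagents that add atoms: 2-ethoxyethanol, CCOCCO
Why: benzylic oxidation by DDQ (hydride abstraction at C4 to a cation stabilised by ring A) and capture by the alcohol anti to the C2 and C3 substituents should give the 4β ether.

Step 12
Reactants: 16 8-bromo-4β-(2-ethoxyethoxy)-5,7,3',4'-tetra-O-benzylepicatechin; 17 3,4,5-tris(benzyloxy)benzoic acid
Product: 18 8-bromo-4β-(2-ethoxyethoxy)-3-O-TBG-5,7,3',4'-tetra-O-benzylepicatechin
Conditions: DCC (1.5 equiv), DMAP (0.3 equiv), CH2Cl2, rt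
Reagents that add atoms: none
Why: Steglich esterification of the secondary C3 hydroxyl installs the protected gallate, which also serves as participating group in steps 14 to 16.

Step 13
Reactants: 18 8-bromo-4β-(2-ethoxyethoxy)-3-O-TBG-5,7,3',4'-tetra-O-benzylepicatechin
Product: 19 6,8-dibromo-4β-(2-ethoxyethoxy)-3-O-TBG-5,7,3',4'-tetra-O-benzylepicatechin (upper-unit electrophile)
Conditions: NBS (1.1 equiv), CH2Cl2, 0 °C to rt
Reagents that add atoms: N-bromosuccinimide, O=C1CCC(=O)N1Br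
Why: a second electrophilic bromination at C6, the only free position of ring A, removes the last nucleophilic site so that the electrophile cannot self-condense.

Step 14
Reactants: 18 8-bromo-4β-(2-ethoxyethoxy)-3-O-TBG-5,7,3',4'-tetra-O-benzylepicatechin
Product: 20 8-bromo-4β-(2,6-dimethylphenylthio)-3-O-TBG-5,7,3',4'-tetra-O-benzylepicatechin (middle unit)
Conditions: 2,6-dimethylbenzenethiol (3 equiv), BF3·OEt2 (0.5 equiv), CH2Cl2, –78 °C to –20 °C
Reagents that add atoms: 2,6-dimethylbenzenethiol, Cc1cccc(C)c1S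
Why: Lewis-acid ionisation of the C4 ether and capture by the thiol; the C3 ester participates on the α face (1,3-dioxolan-2-ylium ion), so sulfur should enter 4β, and excess thiol outcompetes C6 of a second molecule.

**Assembly and deprotection**

Step 15
Reactants: 19 6,8-dibromo-4β-(2-ethoxyethoxy)-3-O-TBG-5,7,3',4'-tetra-O-benzylepicatechin; 20 8-bromo-4β-(2,6-dimethylphenylthio)-3-O-TBG-5,7,3',4'-tetra-O-benzylepicatechin
Product: 21 protected dimer, [6,8-dibromo-3-O-TBG-tetra-O-benzylepicatechin]-(4β→6)-[8-bromo-4β-(2,6-dimethylphenylthio)-3-O-TBG-tetra-O-benzylepicatechin]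
Conditions: 20 (1.5 equiv), TMSOTf (0.3 equiv), 4 Å molecular sieves, CH2Cl2, –78 °C to –40 °C
Reagents that add atoms: none
Why: Friedel–Crafts-type flavan coupling; the oxophilic Lewis acid ionises only the C4 ether of 19 (the hindered thioether of 20 is inert to it), the C3 ester shields the α face, and C6 of 20, the sole free position of its ring A, should attack from the β face to set the 4β→6 bond.

Step 16
Reactants: 21 protected dimer; 12 5,7,3',4'-tetra-O-benzyl-(+)-catechin
Product: 22 protected trimer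
Conditions: 12 (3 equiv), AgBF4 (2 equiv), 2,6-di-tert-butyl-4-methylpyridine (2 equiv), 4 Å molecular sieves, CH2Cl2/THF, –40 °C to 0 °C, dark
Reagents that add atoms: none
Why: thiophilic activation of the C4 thioether by AgBF4 (orthogonal to step 15) and participation of the C3 ester on the α face, followed by attack of C8 of 12, the more nucleophilic ring-A position of a 5,7-di-O-benzyl flavan, should give the 4β→8 bond, while excess 12 limits further reaction of the product.

Step 17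
Reactants: 22 protected trimer
Product: 23 target
Conditions: H2 (1 atm), Pd(OH)2/C, Et3N (3.5 equiv), THF/MeOH/H2O, rt; filtration, lyophilisation, Sephadex LH-20
Reagents that add atoms: none
Why: hydrogenolysis over Pd(OH)2/C should cleave all eighteen benzyl ethers and the three aryl C–Br bonds in one operation, the amine trapping HBr so that the acid-labile interflavan bonds and the gallate esters survive.

**Compound list**

1 | 2,4,6-trihydroxybenzaldehyde | O=Cc1c(O)cc(O)cc1O | starting material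
2 | 4,6-bis(benzyloxy)-2-hydroxybenzaldehyde | O=Cc1c(O)cc(OCc2ccccc2)cc1OCc1ccccc1 | intermediate
3 | 3,5-bis(benzyloxy)-2-vinylphenol | C=Cc1c(O)cc(OCc2ccccc2)cc1OCc1ccccc1 | intermediate
4 | 3,4-bis(benzyloxy)benzaldehyde | O=Cc1ccc(OCc2ccccc2)c(OCc2ccccc2)c1 | starting material
5 | ethyl (E)-3-[3,4-bis(benzyloxy)phenyl]prop-2-enoate | CCOC(=O)/C=C/c1ccc(OCc2ccccc2)c(OCc2ccccc2)c1 | intermediate
6 | (E)-3-[3,4-bis(benzyloxy)phenyl]prop-2-en-1-ol | OC/C=C/c1ccc(OCc2ccccc2)c(OCc2ccccc2)c1 | intermediate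
7 | (E)-3-[3,4-bis(benzyloxy)phenyl]allyl methyl carbonate | COC(=O)OC/C=C/c1ccc(OCc2ccccc2)c(OCc2ccccc2)c1 | intermediate
8 | lithium 3,5-bis(benzyloxy)-2-vinylphenoxide | [Li+].[O-]c1cc(OCc2ccccc2)cc(OCc2ccccc2)c1C=C | intermediate
9 | (S)-1-[3,4-bis(benzyloxy)phenyl]allyl 3,5-bis(benzyloxy)-2-vinylphenyl ether | C=C[C@H](Oc1cc(OCc2ccccc2)cc(OCc2ccccc2)c1C=C)c1ccc(OCc2ccccc2)c(OCc2ccccc2)c1 | intermediate
10 | (S)-5,7-bis(benzyloxy)-2-[3,4-bis(benzyloxy)phenyl]-2H-chromene | O1[C@H](c2ccc(OCc3ccccc3)c(OCc3ccccc3)c2)C=Cc2c1cc(OCc1ccccc1)cc2OCc1ccccc1 | intermediate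
11 | C3-alkylborane of 10 (BH2 on C3, trans to the C2 aryl group) | O1[C@H](c2ccc(OCc3ccccc3)c(OCc3ccccc3)c2)[C@@H](B)Cc2c1cc(OCc1ccccc1)cc2OCc1ccccc1 | intermediate
12 | 5,7,3',4'-tetra-O-benzyl-(+)-catechin, (2R,3S) | O1[C@H](c2ccc(OCc3ccccc3)c(OCc3ccccc3)c2)[C@@H](O)Cc2c1cc(OCc1ccccc1)cc2OCc1ccccc1 | intermediate
13 | (–)-epicatechin, (2R,3R) | O1[C@H](c2ccc(O)c(O)c2)[C@H](O)Cc2c1cc(O)cc2O | starting material
14 | 5,7,3',4'-tetra-O-benzyl-(–)-epicatechin | O1[C@H](c2ccc(OCc3ccccc3)c(OCc3ccccc3)c2)[C@H](O)Cc2c1cc(OCc1ccccc1)cc2OCc1ccccc1 | intermediate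
15 | 8-bromo-5,7,3',4'-tetra-O-benzylepicatechin | O1[C@H](c2ccc(OCc3ccccc3)c(OCc3ccccc3)c2)[C@H](O)Cc2c1c(Br)c(OCc1ccccc1)cc2OCc1ccccc1 | intermediate
16 | 8-bromo-4β-(2-ethoxyethoxy)-5,7,3',4'-tetra-O-benzylepicatechin | O1[C@H](c2ccc(OCc3ccccc3)c(OCc3ccccc3)c2)[C@H](O)[C@@H](OCCOCC)c2c1c(Br)c(OCc1ccccc1)cc2OCc1ccccc1 | intermediate
17 | 3,4,5-tris(benzyloxy)benzoic acid | OC(=O)c1cc(OCc2ccccc2)c(OCc2ccccc2)c(OCc2ccccc2)c1 | starting material
18 | 8-bromo-4β-(2-ethoxyethoxy)-3-O-TBG-5,7,3',4'-tetra-O-benzylepicatechin | O1[C@H](c2ccc(OCc3ccccc3)c(OCc3ccccc3)c2)[C@H](OC(=O)c2cc(OCc3ccccc3)c(OCc3ccccc3)c(OCc3ccccc3)c2)[C@@H](OCCOCC)c2c1c(Br)c(OCc1ccccc1)cc2OCc1ccccc1 | intermediate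
19 | 6,8-dibromo-4β-(2-ethoxyethoxy)-3-O-TBG-5,7,3',4'-tetra-O-benzylepicatechin | O1[C@H](c2ccc(OCc3ccccc3)c(OCc3ccccc3)c2)[C@H](OC(=O)c2cc(OCc3ccccc3)c(OCc3ccccc3)c(OCc3ccccc3)c2)[C@@H](OCCOCC)c2c1c(Br)c(OCc1ccccc1)c(Br)c2OCc1ccccc1 | intermediate
20 | 8-bromo-4β-(2,6-dimethylphenylthio)-3-O-TBG-5,7,3',4'-tetra-O-benzylepicatechin | O1[C@H](c2ccc(OCc3ccccc3)c(OCc3ccccc3)c2)[C@H](OC(=O)c2cc(OCc3ccccc3)c(OCc3ccccc3)c(OCc3ccccc3)c2)[C@@H](Sc2c(C)cccc2C)c2c1c(Br)c(OCc1ccccc1)cc2OCc1ccccc1 | intermediate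
21 | protected (4β→6) dimer carrying the C4 thioether on the lower unit | O1[C@H](c7ccc(OCc9ccccc9)c(OCc9ccccc9)c7)[C@H](OC(=O)c8cc(OCc9ccccc9)c(OCc9ccccc9)c(OCc9ccccc9)c8)[C@@H](c3c(OCc9ccccc9)c4[C@H](Sc5c(C)cccc5C)[C@@H](OC(=O)c8cc(OCc9ccccc9)c(OCc9ccccc9)c(OCc9ccccc9)c8)[C@@H](c7ccc(OCc9ccccc9)c(OCc9ccccc9)c7)Oc4c(Br)c3OCc9ccccc9)c2c1c(Br)c(OCc9ccccc9)c(Br)c2OCc9ccccc9 | intermediate
22 | protected trimer (eighteen benzyl ethers, three aryl bromides) | O1[C@H](c7ccc(OCc9ccccc9)c(OCc9ccccc9)c7)[C@H](OC(=O)c8cc(OCc9ccccc9)c(OCc9ccccc9)c(OCc9ccccc9)c8)[C@@H](c3c(OCc9ccccc9)c4[C@H](c5c(OCc9ccccc9)cc(OCc9ccccc9)c6c5O[C@H](c7ccc(OCc9ccccc9)c(OCc9ccccc9)c7)[C@@H](O)C6)[C@@H](OC(=O)c8cc(OCc9ccccc9)c(OCc9ccccc9)c(OCc9ccccc9)c8)[C@@H](c7ccc(OCc9ccccc9)c(OCc9ccccc9)c7)Oc4c(Br)c3OCc9ccccc9)c2c1c(Br)c(OCc9ccccc9)c(Br)c2OCc9ccccc9 | intermediate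
23 | target | O=C(O[C@@H]1[C@@H](c2c(O)cc3c(c2O)[C@H](c2c(O)cc(O)c4c2O[C@H](c2ccc(O)c(O)c2)[C@@H](O)C4)[C@@H](OC(=O)c2cc(O)c(O)c(O)c2)[C@@H](c2ccc(O)c(O)c2)O3)c2c(O)cc(O)cc2O[C@@H]1c1ccc(O)c(O)c1)c1cc(O)c(O)c(O)c1 | target

**Summary**

Total step count: 17.

Longest linear sequence: 8 steps (steps 3, 4, 5, 6, 7, 8, 16, 17; the sequence 9, 10, 11, 12, 14, 15, 16, 17 is equally long).

Steps most likely to fail:

1. Step 15. The C6 position of 20 is flanked by two benzyloxy groups and deactivated by the C8 bromine, so attack may be sluggish, and the arylthio group may be transferred from 20 to the cation of 19, scrambling the leaving groups. The fallback sets out from 15 and 19 and removes sulfur from the nucleophile. Compound 15 is esterified with 17 (DCC, DMAP, CH2Cl2) to 8-bromo-3-O-TBG-5,7,3',4'-tetra-O-benzylepicatechin F1. Coupling of 19 with excess F1 (TMSOTf, CH2Cl2, –78 °C) should give the (4β→6) dimer with a C4 methylene in its lower unit F2. DDQ oxidation of that methylene in the presence of 2-ethoxyethanol should give the dimeric 4β-(2-ethoxyethoxy) electrophile F3. Coupling of F3 with excess 12 (TMSOTf, CH2Cl2, –78 °C) comes back to the route at 22.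

2. Step 16. Acid liberated during the silver-promoted ionisation may cleave or scramble the existing interflavan bond, and attack may also occur at C6 of 12 or on the product. The fallback sets out from 21 and separates ionisation of the C–S bond from C–C bond formation. Buffered silver-promoted methanolysis (AgOTf, MeOH, 2,6-di-tert-butyl-4-methylpyridine, CH2Cl2) should give the dimeric 4β-methyl ether F4. F4 is then coupled with excess 12 under hard Lewis-acid catalysis (TMSOTf, CH2Cl2, –78 °C), and the route is rejoined at 22.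

3. Step 6. The branched ether carries an electron-rich aryl group and an aryloxide leaving group, so reversible ionisation on iridium may erode the enantiomeric purity and drift towards the linear ether. The fallback sets out from 3 and 7 and replaces asymmetric catalysis by resolution. Branched-selective etherification with an achiral catalyst ([Ir(cod)Cl]2, P(OPh)3, lithium aryloxide of 3, THF) should give the racemic 1-arylallyl 2-vinylaryl ether F5. Ring-closing metathesis as in step 7 gives the racemic 2H-chromene F6. Hydroboration–oxidation as in step 8 gives racemic trans-5,7,3',4'-tetra-O-benzylcatechin F7. Esterification with (S)-O-methylmandelic acid (DCC, DMAP) and separation of the diastereomers by chromatography or crystallisation gives the (2R,3S)-flavan-3-yl (S)-methoxy(phenyl)acetate F8. Methanolysis (K2CO3, MeOH/THF) comes back to the route at 12.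

**Further compounds**

F1 | step 15 | 8-bromo-3-O-TBG-5,7,3',4'-tetra-O-benzylepicatechin | O1[C@H](c2ccc(OCc3ccccc3)c(OCc3ccccc3)c2)[C@H](OC(=O)c2cc(OCc3ccccc3)c(OCc3ccccc3)c(OCc3ccccc3)c2)Cc2c1c(Br)c(OCc1ccccc1)cc2OCc1ccccc1
F2 | step 15 | protected (4β→6) dimer with C4 methylene in the lower unit | O1[C@H](c7ccc(OCc9ccccc9)c(OCc9ccccc9)c7)[C@H](OC(=O)c8cc(OCc9ccccc9)c(OCc9ccccc9)c(OCc9ccccc9)c8)[C@@H](c3c(OCc9ccccc9)c4C[C@@H](OC(=O)c8cc(OCc9ccccc9)c(OCc9ccccc9)c(OCc9ccccc9)c8)[C@@H](c7ccc(OCc9ccccc9)c(OCc9ccccc9)c7)Oc4c(Br)c3OCc9ccccc9)c2c1c(Br)c(OCc9ccccc9)c(Br)c2OCc9ccccc9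
F3 | step 15 | protected (4β→6) dimer with 4β-(2-ethoxyethoxy) group on the lower unit | O1[C@H](c7ccc(OCc9ccccc9)c(OCc9ccccc9)c7)[C@H](OC(=O)c8cc(OCc9ccccc9)c(OCc9ccccc9)c(OCc9ccccc9)c8)[C@@H](c3c(OCc9ccccc9)c4[C@H](OCCOCC)[C@@H](OC(=O)c8cc(OCc9ccccc9)c(OCc9ccccc9)c(OCc9ccccc9)c8)[C@@H](c7ccc(OCc9ccccc9)c(OCc9ccccc9)c7)Oc4c(Br)c3OCc9ccccc9)c2c1c(Br)c(OCc9ccccc9)c(Br)c2OCc9ccccc9
F4 | step 16 | protected (4β→6) dimer with 4β-methoxy group on the lower unit | O1[C@H](c7ccc(OCc9ccccc9)c(OCc9ccccc9)c7)[C@H](OC(=O)c8cc(OCc9ccccc9)c(OCc9ccccc9)c(OCc9ccccc9)c8)[C@@H](c3c(OCc9ccccc9)c4[C@H](OC)[C@@H](OC(=O)c8cc(OCc9ccccc9)c(OCc9ccccc9)c(OCc9ccccc9)c8)[C@@H](c7ccc(OCc9ccccc9)c(OCc9ccccc9)c7)Oc4c(Br)c3OCc9ccccc9)c2c1c(Br)c(OCc9ccccc9)c(Br)c2OCc9ccccc9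
F5 | step 6 | racemic 1-[3,4-bis(benzyloxy)phenyl]allyl 3,5-bis(benzyloxy)-2-vinylphenyl ether | C=CC(Oc1cc(OCc2ccccc2)cc(OCc2ccccc2)c1C=C)c1ccc(OCc2ccccc2)c(OCc2ccccc2)c1
F6 | step 6 | racemic 5,7-bis(benzyloxy)-2-[3,4-bis(benzyloxy)phenyl]-2H-chromene | O1C(c2ccc(OCc3ccccc3)c(OCc3ccccc3)c2)C=Cc2c1cc(OCc1ccccc1)cc2OCc1ccccc1
F7 | step 6 | racemic trans-5,7,3',4'-tetra-O-benzylcatechin (both enantiomers written) | O1[C@H](c2ccc(OCc3ccccc3)c(OCc3ccccc3)c2)[C@@H](O)Cc2c1cc(OCc1ccccc1)cc2OCc1ccccc1.O1[C@@H](c2ccc(OCc3ccccc3)c(OCc3ccccc3)c2)[C@H](O)Cc2c1cc(OCc1ccccc1)cc2OCc1ccccc1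
F8 | step 6 | (2R,3S)-5,7,3',4'-tetra-O-benzylcatechin 3-O-[(S)-methoxy(phenyl)acetate] | O1[C@H](c2ccc(OCc3ccccc3)c(OCc3ccccc3)c2)[C@@H](OC(=O)[C@@H](OC)c2ccccc2)Cc2c1cc(OCc1ccccc1)cc2OCc1ccccc1
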